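**Retrosynthetic overview**

1. Target 22 ⇐ hydrogenolysis of nonabenzyl ether 21 ⇐ hydroboration–oxidation of the C2u=C3u enol ether of flav-2-ene 19 on the face away from ring D, so that C4u relays to C3u and C2u.
2. 19 ⇐ catechol 18 ⇐ oxygenation at C7u, oxidation and tautomerisation of tetrahydrochromen-8-one 14; ring A is aromatised late.
3. Feature: in the upper unit, ring A carries O1u (on C8au) and O8u (on C8u) on adjacent carbons and no oxygen at C5u, so C8u/C8au/C4au is the O=C–C(OH)=C enol of cyclohexane-1,2-dione with C4au as its nucleophilic carbon.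
4. Key disconnections C4u–C4au (Michael addition) and O1u–C2u (cyclodehydration): 14 ⇐ chalcone 10 + cyclohexane-1,2-dione 11; 10 ⇐ 8-formyl-penta-O-benzylcatechin 6 + 3,4-bis(benzyloxy)acetophenone 8.
5. Ring order: rings D, F, E come intact from (+)-catechin and ring B from the acetophenone; ring A enters as the carbocycle of 11; ring C is closed in step 7; ring A is aromatised in step 9.

Key step: step 7

Abbreviations used in names: Bn = benzyl; ArB = 3,4-bis(benzyloxy)phenyl; CatD = (2R,3S)-3,5,7-tris(benzyloxy)-2-[3,4-bis(benzyloxy)phenyl]chroman-8-yl (perbenzylated catechin bonded through C8l). Suffix u marks the upper 7,8-dihydroxyflavan unit (rings A, C, B) and suffix l the lower catechin unit (rings D, F, E). The target is the 2,3-trans-3,4-trans (2R,3S,4S) upper unit linked 4→8 to (2R,3S)-catechin.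

Assumption: the sense of induction of cinchona squaramides for this donor–acceptor pair is not known; the quinine-derived catalyst is written, and should it favour the Si face of the chalcone β-carbon, its quinidine-derived pseudo-enantiomer is the catalyst of step 7.

**Route**

Step 1
Reactants: 1 (+)-catechin
Product: 2 5,7,3',4'-tetra-O-benzyl-(+)-catechin
Conditions: BnBr (4.4 equiv), K2CO3, DMF, 0 °C to rt
Reagents that add atoms: benzyl bromide, BrCc1ccccc1
Why: Williamson etherification in which carbonate ionises only the four phenols and leaves the aliphatic C3l hydroxyl free, with C2l and C3l untouched.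

Step 2
Reactants: 2 5,7,3',4'-tetra-O-benzyl-(+)-catechin
Product: 3 3,5,7,3',4'-penta-O-benzyl-(+)-catechin
Conditions: NaH, BnBr, Bu4NI (cat.), DMF, 0 °C to rt
Reagents that add atoms: benzyl bromide, BrCc1ccccc1
Why: Williamson etherification of the secondary alkoxide; no free phenol remains that could open ring F through a quinone methide, so C2l and C3l keep their configuration.

Step 3
Reactants: 3 3,5,7,3',4'-penta-O-benzyl-(+)-catechin
Product: 4 8-bromo-3,5,7,3',4'-penta-O-benzyl-(+)-catechin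
Conditions: NBS (1.0 equiv), CH2Cl2, −78 °C to rt
Reagents that add atoms: N-bromosuccinimide, O=C1CCC(=O)N1Br
Why: Electrophilic aromatic bromination, in which C8l is the more reactive of the two free positions of the phloroglucinol-type ring D in 5,7-di-O-benzyl flavans and one equivalent of NBS at low temperature limits attack at C6l.

Step 4
Reactants: 4 8-bromo-3,5,7,3',4'-penta-O-benzyl-(+)-catechin
Product: 6 8-formyl-3,5,7,3',4'-penta-O-benzyl-(+)-catechin (CatD–CHO), via aryllithium 5 (not isolated)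
Conditions: n-BuLi (1.1 equiv), THF, −78 °C; DMF, −78 to 0 °C; aq NH4Cl
Reagents that add atoms: N,N-dimethylformamide, CN(C)C=O
Why: Bromine–lithium exchange, which is faster than benzylic deprotonation at −78 °C, followed by formylation of the aryllithium with DMF and release of the aldehyde on aqueous work-up.

Step 5
Reactants: 7 3,4-dihydroxyacetophenone
Product: 8 3,4-bis(benzyloxy)acetophenone
Conditions: BnBr (2.2 equiv), K2CO3, DMF, rt
Reagents that add atoms: benzyl bromide, BrCc1ccccc1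
Why: Williamson etherification of the two phenols; the methyl ketone is not alkylated under carbonate.

Step 6
Reactants: 6 8-formyl-3,5,7,3',4'-penta-O-benzyl-(+)-catechin; 8 3,4-bis(benzyloxy)acetophenone
Product: 10 (E)-1-ArB-3-CatD-prop-2-en-1-one (chalcone), via aldol adduct 9 (not isolated)
Conditions: KOH (50% aq), EtOH/THF, rt to 40 °C
Reagents that add atoms: none
Why: Claisen–Schmidt condensation, in which the aldehyde has no α-hydrogen and E1cB dehydration of the aldol gives the conjugated (E)-enone as the thermodynamic isomer, as 2,4,6-trialkoxybenzaldehydes are known to do.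

Step 7
Reactants: 10 (E)-1-ArB-3-CatD-prop-2-en-1-one; 11 cyclohexane-1,2-dione (3 equiv)
Product: 14 (4S)-2-ArB-4-CatD-4,5,6,7-tetrahydro-8H-chromen-8-one, via Michael adduct 12 (not isolated), via cyclic hemiketal 13 (not isolated)
Conditions: quinine-derived 3,5-bis(trifluoromethyl)phenyl squaramide (10–20 mol %), toluene (1 M), 25–40 °C; then TsOH·H2O (0.3 equiv), 4 Å MS, rt
Reagents that add atoms: none
Why: Proposed new method: the quinuclidine nitrogen of the catalyst deprotonates the enol of 11 (pKa about 10) while the squaramide NH pair hydrogen-bonds the chalcone carbonyl, and the soft enolate carbon (the future C4au) adds to the Re face of the β-carbon (the future C4u) to give 12; re-enolisation then puts the enol hydroxyl (the future O1u) in a 1,5-relation to the aryl ketone, which it attacks in a 6-exo-trig hemiketalisation to 13, and TsOH with molecular sieves removes water to give the 4H-pyran 14, so that ring C is closed by the C4u–C4au and O1u–C2u bonds. The closest known reaction types are the cinchona squaramide- and thiourea-catalysed Michael addition–cyclisation reactions of cyclohexane-1,2-dione with β,γ-unsaturated α-keto esters and with arylidenemalononitriles to 4H-chromen-8-one derivatives, and the additions of nitroalkanes and malonates to chalcones under the same bifunctional catalysts; a 1,2-dione donor on a chalcone whose β-aryl group is a di-ortho-oxygenated, electron-rich flavan ring has not been shown. The only new stereocentre, C4u, is set by the catalyst, which has to override the weak bias of the remote C2l and C3l centres of the catechin unit. The step needs carbon rather than oxygen attack of the ambident enolate, which the soft enol terminus and the soft conjugate acceptor secure, and Michael–hemiketal rather than Michael–aldol closure, which follows because no enamine activates the α-methylene of the aryl ketone. Retro-Michael erosion of C4u is limited because the acid, added as soon as the addition is complete, protonates the amine catalyst and starts the mild dehydration at room temperature.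

Step 8
Reactants: 14 (4S)-2-ArB-4-CatD-4,5,6,7-tetrahydro-8H-chromen-8-one
Product: 16 (4S,7RS)-2-ArB-4-CatD-7-hydroxy-4,5,6,7-tetrahydro-8H-chromen-8-one, via lithium enolate 15 (not isolated)
Conditions: LiN(iPr)2 (1.2 equiv), THF, −78 °C; 2-(phenylsulfonyl)-3-phenyloxaziridine, −78 °C; aq NH4Cl
Reagents that add atoms: 2-(phenylsulfonyl)-3-phenyloxaziridine (Davis oxaziridine), O=S(=O)(N1OC1c1ccccc1)c1ccccc1
Why: Kinetic α'-deprotonation of the enone at C7u by the hindered amide base and electrophilic hydroxylation of the cross-conjugated enolate (Davis oxidation), the neutral C2u=C3u enol ether being inert to the oxaziridine and the configuration of the new carbinol carbon C7u being irrelevant because step 9 removes it.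

Step 9
Reactants: 16 (4S,7RS)-2-ArB-4-CatD-7-hydroxy-4,5,6,7-tetrahydro-8H-chromen-8-one
Product: 18 (4S)-2-ArB-4-CatD-4H-chromene-7,8-diol (catechol), via ene-dione 17 (not isolated)
Conditions: (COCl)2, DMSO, CH2Cl2, −78 °C; Et3N, −78 °C to rt, under argon; aq NH4Cl/Na2S2O4 work-up, used at once
Reagents that add atoms: none
Why: Swern oxidation of the acyloin gives the 7,8-dione 17, which together with the C4au=C8au double bond is a keto tautomer of the catechol and aromatises under the triethylamine present by enolisation through C6u and C5u, while the activated sulfoxide is consumed before the catechol appears and cannot oxidise it to the quinone.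

Step 10
Reactants: 18 (4S)-2-ArB-4-CatD-4H-chromene-7,8-diol
Product: 19 (4S)-7,8-bis(benzyloxy)-2-ArB-4-CatD-4H-chromene (perbenzylated flav-2-ene)
Conditions: BnBr (2.5 equiv), K2CO3, DMF, rt, argon
Reagents that add atoms: benzyl bromide, BrCc1ccccc1
Why: Williamson etherification of both catechol hydroxyls, which removes the air-sensitive catechol and gives one protecting group throughout.

Step 11
Reactants: 19 (4S)-7,8-bis(benzyloxy)-2-ArB-4-CatD-4H-chromene
Product: 21 (2R,3S,4S)-7,8-bis(benzyloxy)-2-ArB-4-CatD-chroman-3-ol, via alkylborane 20 (not isolated)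
Conditions: BH3·THF (excess), THF, 0 °C to rt; then NaOH (3 M aq), H2O2 (30%), 0 °C to rt
Reagents that add atoms: hydrogen peroxide, OO
Why: Hydroboration–oxidation of the cyclic enol ether, as known for flav-2-enes: boron adds to C3u (β to O1u, the less substituted carbon) and hydrogen to C2u in a syn addition on the face opposite the ring D substituent at C4u, and oxidation with retention gives the 2,3-trans-3,4-trans alcohol, so C4u controls both C3u and C2u.

Step 12
Reactants: 21 (2R,3S,4S)-7,8-bis(benzyloxy)-2-ArB-4-CatD-chroman-3-ol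
Product: 22 CNP0231186.1, (2R,3S,4S)-2-(3,4-dihydroxyphenyl)-4-[(2R,3S)-2-(3,4-dihydroxyphenyl)-3,5,7-trihydroxychroman-8-yl]chromane-3,7,8-triol
Conditions: H2 (1 atm), Pd(OH)2 on carbon, THF/MeOH/H2O, rt
Reagents that add atoms: none
Why: Catalytic hydrogenolysis of the nine benzyl ethers, under which the C2–O1 ether bonds and the C4u–C8l interflavan bond of benzylated proanthocyanidins are known to survive and no stereocentre is touched.

**Compound list**

1 | (+)-catechin, (2R,3S)-2-(3,4-dihydroxyphenyl)chromane-3,5,7-triol | Oc1cc(O)c2c(c1)O[C@H](c1ccc(O)c(O)c1)[C@@H](O)C2 | starting material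
2 | 5,7,3',4'-tetra-O-benzyl-(+)-catechin, (2R,3S)-5,7-bis(benzyloxy)-2-[3,4-bis(benzyloxy)phenyl]chroman-3-ol | C(c1ccccc1)Oc1cc(OCc2ccccc2)c2c(c1)O[C@H](c1ccc(OCc3ccccc3)c(OCc3ccccc3)c1)[C@@H](O)C2 | intermediate
3 | 3,5,7,3',4'-penta-O-benzyl-(+)-catechin, (2R,3S)-3,5,7-tris(benzyloxy)-2-[3,4-bis(benzyloxy)phenyl]chromane | C(c1ccccc1)Oc1cc(OCc2ccccc2)c2c(c1)O[C@H](c1ccc(OCc3ccccc3)c(OCc3ccccc3)c1)[C@@H](OCc1ccccc1)C2 | intermediate
4 | 8-bromo-3,5,7,3',4'-penta-O-benzyl-(+)-catechin (2R,3S) | Brc1c(OCc2ccccc2)cc(OCc2ccccc2)c2c1O[C@H](c1ccc(OCc3ccccc3)c(OCc3ccccc3)c1)[C@@H](OCc1ccccc1)C2 | intermediate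
5 | 8-lithio-3,5,7,3',4'-penta-O-benzyl-(+)-catechin (2R,3S), aryllithium | [Li]c1c(OCc2ccccc2)cc(OCc2ccccc2)c2c1O[C@H](c1ccc(OCc3ccccc3)c(OCc3ccccc3)c1)[C@@H](OCc1ccccc1)C2 | intermediate
6 | 8-formyl-3,5,7,3',4'-penta-O-benzyl-(+)-catechin, (2R,3S)-3,5,7-tris(benzyloxy)-2-[3,4-bis(benzyloxy)phenyl]chromane-8-carbaldehyde | O=Cc1c(OCc2ccccc2)cc(OCc2ccccc2)c2c1O[C@H](c1ccc(OCc3ccccc3)c(OCc3ccccc3)c1)[C@@H](OCc1ccccc1)C2 | intermediate
7 | 3,4-dihydroxyacetophenone | CC(=O)c1ccc(O)c(O)c1 | starting material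
8 | 3,4-bis(benzyloxy)acetophenone | CC(=O)c1ccc(OCc2ccccc2)c(OCc2ccccc2)c1 | intermediate
9 | aldol adduct, 1-ArB-3-CatD-3-hydroxypropan-1-one (carbinol carbon unassigned) | O=C(CC(O)c1c(OCc2ccccc2)cc(OCc2ccccc2)c2c1O[C@H](c1ccc(OCc3ccccc3)c(OCc3ccccc3)c1)[C@@H](OCc1ccccc1)C2)c1ccc(OCc2ccccc2)c(OCc2ccccc2)c1 | intermediate
10 | (E)-chalcone, (E)-1-[3,4-bis(benzyloxy)phenyl]-3-[(2R,3S)-3,5,7-tris(benzyloxy)-2-[3,4-bis(benzyloxy)phenyl]chroman-8-yl]prop-2-en-1-one | O=C(/C=C/c1c(OCc2ccccc2)cc(OCc2ccccc2)c2c1O[C@H](c1ccc(OCc3ccccc3)c(OCc3ccccc3)c1)[C@@H](OCc1ccccc1)C2)c1ccc(OCc2ccccc2)c(OCc2ccccc2)c1 | intermediate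
11 | cyclohexane-1,2-dione | O=C1CCCCC1=O | starting material
12 | Michael adduct, 2-hydroxy-3-[(1S)-3-ArB-3-oxo-1-CatD-propyl]cyclohex-2-en-1-one | O=C1CCCC(=C1O)[C@H](CC(=O)c1ccc(OCc3ccccc3)c(OCc3ccccc3)c1)c1c(OCc3ccccc3)cc(OCc3ccccc3)c3c1O[C@H](c1ccc(OCc4ccccc4)c(OCc4ccccc4)c1)[C@@H](OCc1ccccc1)C3 | intermediate
13 | cyclic hemiketal, (4S)-2-ArB-4-CatD-2-hydroxy-2,3,4,5,6,7-hexahydro-8H-chromen-8-one (C2u unassigned) | O=C1CCCC2=C1OC(O)(c1ccc(OCc3ccccc3)c(OCc3ccccc3)c1)C[C@@H]2c1c(OCc3ccccc3)cc(OCc3ccccc3)c3c1O[C@H](c1ccc(OCc4ccccc4)c(OCc4ccccc4)c1)[C@@H](OCc1ccccc1)C3 | intermediate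
14 | (4S)-2-ArB-4-CatD-4,5,6,7-tetrahydro-8H-chromen-8-one | O=C1CCCC2=C1OC(c1ccc(OCc3ccccc3)c(OCc3ccccc3)c1)=C[C@@H]2c1c(OCc3ccccc3)cc(OCc3ccccc3)c3c1O[C@H](c1ccc(OCc4ccccc4)c(OCc4ccccc4)c1)[C@@H](OCc1ccccc1)C3 | intermediate
15 | lithium C7u=C8u enolate of 14 (4S) | [Li]OC1=CCCC2=C1OC(c1ccc(OCc3ccccc3)c(OCc3ccccc3)c1)=C[C@@H]2c1c(OCc3ccccc3)cc(OCc3ccccc3)c3c1O[C@H](c1ccc(OCc4ccccc4)c(OCc4ccccc4)c1)[C@@H](OCc1ccccc1)C3 | intermediate
16 | (4S,7RS)-2-ArB-4-CatD-7-hydroxy-4,5,6,7-tetrahydro-8H-chromen-8-one | O=C1C(O)CCC2=C1OC(c1ccc(OCc3ccccc3)c(OCc3ccccc3)c1)=C[C@@H]2c1c(OCc3ccccc3)cc(OCc3ccccc3)c3c1O[C@H](c1ccc(OCc4ccccc4)c(OCc4ccccc4)c1)[C@@H](OCc1ccccc1)C3 | intermediate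
17 | ene-dione, (4S)-2-ArB-4-CatD-5,6-dihydro-4H-chromene-7,8-dione | O=C1C(=O)CCC2=C1OC(c1ccc(OCc3ccccc3)c(OCc3ccccc3)c1)=C[C@@H]2c1c(OCc3ccccc3)cc(OCc3ccccc3)c3c1O[C@H](c1ccc(OCc4ccccc4)c(OCc4ccccc4)c1)[C@@H](OCc1ccccc1)C3 | intermediate
18 | catechol, (4S)-2-ArB-4-CatD-4H-chromene-7,8-diol | Oc1c(O)ccc2c1OC(c1ccc(OCc3ccccc3)c(OCc3ccccc3)c1)=C[C@@H]2c1c(OCc3ccccc3)cc(OCc3ccccc3)c3c1O[C@H](c1ccc(OCc4ccccc4)c(OCc4ccccc4)c1)[C@@H](OCc1ccccc1)C3 | intermediate
19 | (4S)-7,8-bis(benzyloxy)-2-ArB-4-CatD-4H-chromene | C(c1ccccc1)Oc1c(OCc3ccccc3)ccc2c1OC(c1ccc(OCc3ccccc3)c(OCc3ccccc3)c1)=C[C@@H]2c1c(OCc3ccccc3)cc(OCc3ccccc3)c3c1O[C@H](c1ccc(OCc4ccccc4)c(OCc4ccccc4)c1)[C@@H](OCc1ccccc1)C3 | intermediate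
20 | C3u alkylborane of 19 (BH2 on C3u anti to ring D, trans to ring B; H on C2u cis to boron) | C(c1ccccc1)Oc1ccc([C@H]2Oc3c(ccc(OCc5ccccc5)c3OCc5ccccc5)[C@@H](c3c(OCc5ccccc5)cc(OCc5ccccc5)c4c3O[C@H](c3ccc(OCc5ccccc5)c(OCc5ccccc5)c3)[C@@H](OCc3ccccc3)C4)[C@@H]2B)cc1OCc1ccccc1 | intermediate
21 | (2R,3S,4S)-7,8-bis(benzyloxy)-2-[3,4-bis(benzyloxy)phenyl]-4-[(2R,3S)-3,5,7-tris(benzyloxy)-2-[3,4-bis(benzyloxy)phenyl]chroman-8-yl]chroman-3-ol | C(c1ccccc1)Oc1ccc([C@H]2Oc3c(ccc(OCc5ccccc5)c3OCc5ccccc5)[C@@H](c3c(OCc5ccccc5)cc(OCc5ccccc5)c4c3O[C@H](c3ccc(OCc5ccccc5)c(OCc5ccccc5)c3)[C@@H](OCc3ccccc3)C4)[C@@H]2O)cc1OCc1ccccc1 | intermediate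
22 | CNP0231186.1, (2R,3S,4S)-2-(3,4-dihydroxyphenyl)-4-[(2R,3S)-2-(3,4-dihydroxyphenyl)-3,5,7-trihydroxychroman-8-yl]chromane-3,7,8-triol | Oc1ccc([C@H]2Oc3c(ccc(O)c3O)[C@@H](c3c(O)cc(O)c4c3O[C@H](c3ccc(O)c(O)c3)[C@@H](O)C4)[C@@H]2O)cc1O | target

**Step count**

Total: 12 steps. Longest linear sequence: 11 steps (steps 1–4 and 6–12 from (+)-catechin).

**Steps most likely to fail**

Step 7 (proposed new method). The conjugate addition may stall at the electron-rich, doubly ortho-shielded β-carbon, or run with poor facial selectivity, or lose C4u by retro-Michael reaction before dehydration. The fallback uses known flavylium chemistry; it sets out from 8 and 3 and rejoins the route at 19. Bought 2,3,4-trihydroxybenzaldehyde (O=Cc1ccc(O)c(O)c1O) is perbenzylated (BnBr, K2CO3, DMF) to 2,3,4-tris(benzyloxy)benzaldehyde F1. Chelation-assisted removal of the ortho benzyl group (MgBr2·OEt2, toluene/Et2O) gives 3,4-bis(benzyloxy)-2-hydroxybenzaldehyde F2. Acid-mediated aldol condensation and cyclodehydration of F2 with acetophenone 8 (HCl gas, EtOAc, 0 °C) should give 7,8-bis(benzyloxy)-2-[3,4-bis(benzyloxy)phenyl]chromenylium chloride F3. Friedel–Crafts-type addition of C8l of penta-O-benzylcatechin 3 to C4 of this flavylium salt (MeCN/CH2Cl2, solid NaHCO3) is the known route to 4-arylflav-2-enes. It has no control at C4u, so 19 would be separated by chromatography from its C4u epimer, (4R)-7,8-bis(benzyloxy)-2-ArB-4-CatD-4H-chromene F4. The route continues with step 11.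

Step 8. Deprotonation may occur at the γ positions (C5u, or the doubly allylic and benzylic C4u–H) instead of C7u, giving wrong-site oxygenation or loss of the C4u configuration. The fallback avoids strong base; it sets out from 14, rejoins at 18 and replaces steps 8 and 9. Aerobic dehydrogenation of the cyclohexenone (Pd(OCOCF3)2 cat., 2-(dimethylamino)pyridine, O2, DMSO, 80 °C) gives the phenol (4S)-2-ArB-4-CatD-4H-chromen-8-ol F5. Magnesium-mediated ortho-formylation (MgCl2, Et3N, paraformaldehyde, MeCN, reflux) at the only free ortho position, C7u, gives the salicylaldehyde (4S)-2-ArB-4-CatD-8-hydroxy-4H-chromene-7-carbaldehyde F6. Dakin oxidation (H2O2, NaOH, THF/H2O) then gives catechol 18.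

Step 11. The facial preference of the borane may be insufficient, or the β-alkoxyborane may undergo β-elimination with opening of ring C. The fallback sets out from 19 and rejoins at 21. Dihydroxylation of the enol ether on the face away from ring D (K2OsO4·2H2O cat., N-methylmorpholine N-oxide, acetone/H2O) gives the hemiketal diol (3S,4S)-7,8-bis(benzyloxy)-2-ArB-4-CatD-chromane-2,3-diol F7. Ionic hydrogenation of the hemiketal (Et3SiH, BF3·OEt2, CH2Cl2, −78 °C) through the C2u oxocarbenium ion should deliver hydride axially, cis to the pseudo-equatorial C3u hydroxyl, leaving ring B equatorial and trans to it, which is 21.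

**Further compounds**

F1 | step 7 | 2,3,4-tris(benzyloxy)benzaldehyde | O=Cc1ccc(OCc2ccccc2)c(OCc2ccccc2)c1OCc1ccccc1
F2 | step 7 | 3,4-bis(benzyloxy)-2-hydroxybenzaldehyde | O=Cc1ccc(OCc2ccccc2)c(OCc2ccccc2)c1O
F3 | step 7 | 7,8-bis(benzyloxy)-2-[3,4-bis(benzyloxy)phenyl]chromenylium chloride | [Cl-].C(c1ccccc1)Oc1ccc(-c2ccc3ccc(OCc4ccccc4)c(OCc4ccccc4)c3[o+]2)cc1OCc1ccccc1
F4 | step 7 | (4R)-7,8-bis(benzyloxy)-2-ArB-4-CatD-4H-chromene, C4u epimer of 19 | C(c1ccccc1)Oc1c(OCc3ccccc3)ccc2c1OC(c1ccc(OCc3ccccc3)c(OCc3ccccc3)c1)=C[C@H]2c1c(OCc3ccccc3)cc(OCc3ccccc3)c3c1O[C@H](c1ccc(OCc4ccccc4)c(OCc4ccccc4)c1)[C@@H](OCc1ccccc1)C3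
F5 | step 8 | (4S)-2-ArB-4-CatD-4H-chromen-8-ol | Oc1cccc2c1OC(c1ccc(OCc3ccccc3)c(OCc3ccccc3)c1)=C[C@@H]2c1c(OCc3ccccc3)cc(OCc3ccccc3)c3c1O[C@H](c1ccc(OCc4ccccc4)c(OCc4ccccc4)c1)[C@@H](OCc1ccccc1)C3
F6 | step 8 | (4S)-2-ArB-4-CatD-8-hydroxy-4H-chromene-7-carbaldehyde | Oc1c(C=O)ccc2c1OC(c1ccc(OCc3ccccc3)c(OCc3ccccc3)c1)=C[C@@H]2c1c(OCc3ccccc3)cc(OCc3ccccc3)c3c1O[C@H](c1ccc(OCc4ccccc4)c(OCc4ccccc4)c1)[C@@H](OCc1ccccc1)C3
F7 | step 11 | (3S,4S)-7,8-bis(benzyloxy)-2-ArB-4-CatD-chromane-2,3-diol (hemiketal, C2u unassigned) | C(c1ccccc1)Oc1ccc(C2(O)Oc3c(ccc(OCc5ccccc5)c3OCc5ccccc5)[C@@H](c3c(OCc5ccccc5)cc(OCc5ccccc5)c4c3O[C@H](c3ccc(OCc5ccccc5)c(OCc5ccccc5)c3)[C@@H](OCc3ccccc3)C4)[C@@H]2O)cc1OCc1ccccc1
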